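**Plan**

- Retrosynthesis: cut the macrolactone C(=O)–O bond at the methyl carbinol, then add water across the exocyclic enol ether (giving a hemiketal). Next cut the butyrolactone at its Cα–Cβ bond and its ring C(=O)–O bond, which gives a hemiketal β-keto ester and an acyclic γ-hydroxy enone.
- The β-keto ester goes back to ethyl acetate and the bicyclic lactone 9. In 9 the ring-fusion bond C-3a–C-7a and the lactone bond O-1–C-2 are cut together, giving the acyclic dialdehyde 6. The enone is cut at its C=C bond (cross-metathesis).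
- Enabling feature: in the furo[3,2-b]pyran unit the enol-ether carbon C-2 is at carboxyl level and lies 1,4 to O-1 on C-7a, while C-3a carries the pyran oxygen O-4. C-3a is therefore the β-carbon of a 3-alkoxyacrolein and C-7a an aldehyde carbon: two acceptor carbons held at six-ring distance by O-4, which a carbene-generated homoenolate can join with lactonisation.
- Forward order: pyran and furanone rings together (step 5), acetate Claisen addition, butyrolactone by Michael addition–lactonisation, enol ether by dehydration, ten-membered lactone last.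
- Stereochemistry: the two C-methyl carbinols come from 1 and 12, and the lactone γ-carbon from 16. The two ring-fusion centres are set in the key step under control of the C-5 methyl group. The lactone β-carbon (trans) and the (E)-alkene are set under thermodynamic control.

Key step: step 5

Remark: 1, 12 and 16 are taken as purchasable enantiopure building blocks (16 is otherwise available from tert-butyl acetate and acrolein by aldol addition and lipase resolution); 11, 18 and 19 are drawn as cyclic hemiketals, which equilibrate with the open β-keto ester forms.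

**Step 1**
Reactants: 1 (2R)-hex-5-en-2-ol; 2 ethyl propiolate
Product: 3 ethyl (2E)-3-{[(2R)-hex-5-en-2-yl]oxy}prop-2-enoate
Conditions: N-methylmorpholine, CH2Cl2, rt
Reagents that add atoms: none
Why: amine-catalysed oxa-Michael addition of a secondary alcohol to a propiolate should give the (E)-β-alkoxyacrylate without touching the carbinol centre.

**Step 2**
Reactants: 3 ethyl (2E)-3-{[(2R)-hex-5-en-2-yl]oxy}prop-2-enoate
Product: 4 (2E)-3-{[(2R)-hex-5-en-2-yl]oxy}prop-2-en-1-ol
Conditions: i-Bu2AlH (2.5 equiv), CH2Cl2, −78 °C; aq. Rochelle salt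
Reagents that add atoms: none
Why: 1,2-reduction of the vinylogous carbonate ester by i-Bu2AlH at low temperature should stop at the allylic alcohol and leave the isolated alkene alone.

**Step 3**
Reactants: 4 (2E)-3-{[(2R)-hex-5-en-2-yl]oxy}prop-2-en-1-ol
Product: 5 (2E)-3-{[(2R)-hex-5-en-2-yl]oxy}prop-2-enal
Conditions: MnO2 (excess), CH2Cl2, rt
Reagents that add atoms: none
Why: MnO2 oxidation is selective for the allylic alcohol and should give the 3-alkoxyacrolein with the (E) geometry retained.

**Step 4**
Reactants: 5 (2E)-3-{[(2R)-hex-5-en-2-yl]oxy}prop-2-enal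
Product: 6 (4R)-4-{[(1E)-3-oxoprop-1-en-1-yl]oxy}pentanal
Conditions: K2OsO4·2H2O (2 mol %), NaIO4, 2,6-lutidine, dioxane–H2O, rt
Reagents that add atoms: sodium periodate, [Na+].[O-]I(=O)(=O)=O (terminal oxidant that supplies the aldehyde oxygen through the osmium catalyst)
Why: Lemieux–Johnson cleavage should pick the unhindered terminal alkene, because the push–pull alkene of the vinylogous formate is electron-poor toward osmylation and lutidine buffers the medium.

**Step 5**
Reactants: 6 (4R)-4-{[(1E)-3-oxoprop-1-en-1-yl]oxy}pentanal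
Product: 9 (3aS,5R,7aS)-5-methylhexahydro-2H-furo[3,2-b]pyran-2-one, via Breslow intermediate 7 (not isolated), via acyl azolium alkoxide 8 (not isolated)
Conditions: 1,3-bis(2,4,6-trimethylphenyl)imidazolium chloride (10 mol %), DBU (10 mol %), THF (0.02 M), rt to 40 °C
Reagents that add atoms: none
Why: Proposed new method: the free carbene adds to the enal carbonyl of 6 and proton transfer gives the alkoxy-substituted extended Breslow intermediate 7, whose β-carbon (the O-bearing carbon, turned from acceptor into donor) attacks the tethered aldehyde carbon; the new alkoxide in 8 then acylates on the acyl azolium and releases the carbene, so the ring-fusion C–C bond and the lactone O–C(=O) bond arise in one catalytic turnover. The closest known reaction type is the carbene-catalysed homoenolate annulation of enals with aldehydes or tethered ketones to γ-butyrolactones; a β-alkoxy enal as homoenolate precursor is the untested element. The pyran ring closes 6-exo-trig (carbon nucleophile on C=O) and the lactone ring 5-exo-trig (alkoxide on the acyl azolium carbonyl). C-3a is set by the existing C-5 methyl centre through a chair-like transition state with methyl and enol side chain both equatorial (2,6-cis); C-7a is set relative to C-3a because only the cis alkoxide reaches the acyl azolium in a strain-free 5-exo closure while the C–C bond formation is reversible, so turnover should drain the cis adduct. The step needs homoenolate reactivity of the enal to win over acyl-anion (Stetter or benzoin) reactivity of the saturated aldehyde; the N-mesityl imidazolylidene (which favours Breslow formation on enals), the poor acceptor quality of a vinylogous formate and high dilution should secure this.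

**Step 6**
Reactants: 9 (3aS,5R,7aS)-5-methylhexahydro-2H-furo[3,2-b]pyran-2-one; 10 ethyl acetate
Product: 11 ethyl 2-[(3aS,5R,7aS)-2-hydroxy-5-methylhexahydro-2H-furo[3,2-b]pyran-2-yl]acetate
Conditions: LiN(i-Pr)2, 10, THF, −78 °C; then 9, −78 °C; AcOH quench
Reagents that add atoms: none
Why: Claisen-type addition of the lithium ester enolate to the lactone carbonyl should stop at the tetrahedral adduct at −78 °C and give the cyclic hemiketal β-keto ester on protonation, the three stereocentres not being involved.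

**Step 7**
Reactants: 12 (5R)-5-methyldihydrofuran-2(3H)-one ((R)-γ-valerolactone)
Product: 13 (4R)-4-hydroxy-N-methoxy-N-methylpentanamide
Conditions: MeNH(OMe)·HCl, i-PrMgCl, THF, −20 to 0 °C
Reagents that add atoms: N,O-dimethylhydroxylamine hydrochloride, CNOC.Cl
Why: Weinreb amide formation by aminolysis of the lactone with the magnesium amide opens the ring with retention at the carbinol centre.

**Step 8**
Reactants: 13 (4R)-4-hydroxy-N-methoxy-N-methylpentanamide
Product: 14 (4R)-4-[(tert-butyldimethylsilyl)oxy]-N-methoxy-N-methylpentanamide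
Conditions: TBSCl, imidazole, DMF, rt
Reagents that add atoms: tert-butyldimethylsilyl chloride, CC(C)(C)[Si](C)(C)Cl
Why: standard silyl ether protection blocks relactonisation and masks the carbinol for the following steps.

**Step 9**
Reactants: 14 (4R)-4-[(tert-butyldimethylsilyl)oxy]-N-methoxy-N-methylpentanamide
Product: 15 (6R)-6-[(tert-butyldimethylsilyl)oxy]hept-1-en-3-one
Conditions: CH2=CHMgBr, THF, 0 °C; inverse quench into cold aq. HCl
Reagents that add atoms: vinylmagnesium bromide, C=C[Mg]Br
Why: Weinreb ketone synthesis: the vinyl Grignard reagent adds once through the stable magnesium chelate, and the inverse acidic quench should prevent conjugate addition of the released amine.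

**Step 10**
Reactants: 15 (6R)-6-[(tert-butyldimethylsilyl)oxy]hept-1-en-3-one; 16 tert-butyl (3S)-3-hydroxypent-4-enoate
Product: 17 tert-butyl (3S,4E,9R)-9-[(tert-butyldimethylsilyl)oxy]-3-hydroxy-6-oxodec-4-enoate
Conditions: (H2IMes)Cl2Ru=CH(C6H4-2-O-i-Pr) (second-generation Hoveyda–Grubbs catalyst, 5 mol %), 15 (2 equiv), CH2Cl2, 40 °C
Reagents that add atoms: none
Why: olefin cross-metathesis of a secondary allylic alcohol with an alkyl vinyl ketone should favour the cross product as the (E)-enone, and neither stereocentre takes part.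

**Step 11**
Reactants: 11 ethyl 2-[(3aS,5R,7aS)-2-hydroxy-5-methylhexahydro-2H-furo[3,2-b]pyran-2-yl]acetate; 17 tert-butyl (3S,4E,9R)-9-[(tert-butyldimethylsilyl)oxy]-3-hydroxy-6-oxodec-4-enoate
Product: 19 tert-butyl 2-[(2S,3R)-3-{(5R)-5-[(tert-butyldimethylsilyl)oxy]-2-oxohexyl}-4-[(3aS,5R,7aS)-2-hydroxy-5-methylhexahydro-2H-furo[3,2-b]pyran-2-yl]-5-oxooxolan-2-yl]acetate, via Michael adduct 18 (not isolated)
Conditions: Cs2CO3 (0.5 equiv), MeCN, 0 °C to rt
Reagents that add atoms: none
Why: Michael addition of the β-keto ester (open form of 11) to the enone followed by lactonisation of the γ-hydroxy ester should set the lactone β-carbon trans to the γ side chain under thermodynamic control, since retro-Michael and 5-exo re-addition through the ester-tethered keto ester equilibrate the adduct.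

**Step 12**
Reactants: 19 tert-butyl 2-[(2S,3R)-3-{(5R)-5-[(tert-butyldimethylsilyl)oxy]-2-oxohexyl}-4-[(3aS,5R,7aS)-2-hydroxy-5-methylhexahydro-2H-furo[3,2-b]pyran-2-yl]-5-oxooxolan-2-yl]acetate
Product: 20 2-[(2S,3R,4E)-3-[(5R)-5-hydroxy-2-oxohexyl]-4-[(3aS,5R,7aS)-5-methylhexahydro-2H-furo[3,2-b]pyran-2-ylidene]-5-oxooxolan-2-yl]acetic acid
Conditions: CF3CO2H, CH2Cl2, 0 °C to rt; then THF–H2O
Reagents that add atoms: none
Why: acid-catalysed dehydration of the hemiketal should give the conjugated exocyclic enol ether, whose (E) geometry (ring oxygen anti to the lactone carbonyl) is the thermodynamic one, while the same acid cleaves the tert-butyl ester and the silyl ether.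

**Step 13**
Reactants: 20 2-[(2S,3R,4E)-3-[(5R)-5-hydroxy-2-oxohexyl]-4-[(3aS,5R,7aS)-5-methylhexahydro-2H-furo[3,2-b]pyran-2-ylidene]-5-oxooxolan-2-yl]acetic acid
Product: 22 cordycicadin D, via mixed anhydride 21 (not isolated)
Conditions: 2-methyl-6-nitrobenzoic anhydride, DMAP, Et3N, CH2Cl2 (1 mM, slow addition), rt
Reagents that add atoms: none
Why: Shiina macrolactonisation under high dilution should close the ten-membered lactone with retention at the carbinol centre, the trans-fused butyrolactone and the ring ketone pre-organising the chain.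

**Compound list**

1 | (2R)-hex-5-en-2-ol | C[C@@H](O)CCC=C | starting material
2 | ethyl propiolate | C#CC(=O)OCC | starting material
3 | ethyl (2E)-3-{[(2R)-hex-5-en-2-yl]oxy}prop-2-enoate | C=CCC[C@@H](C)O/C=C/C(=O)OCC | intermediate
4 | (2E)-3-{[(2R)-hex-5-en-2-yl]oxy}prop-2-en-1-ol | C=CCC[C@@H](C)O/C=C/CO | intermediate
5 | (2E)-3-{[(2R)-hex-5-en-2-yl]oxy}prop-2-enal | C=CCC[C@@H](C)O/C=C/C=O | intermediate
6 | (4R)-4-{[(1E)-3-oxoprop-1-en-1-yl]oxy}pentanal | O=CCC[C@@H](C)O/C=C/C=O | intermediate
7 | Breslow intermediate: (4R)-4-{[(1E)-3-hydroxy-3-[1,3-bis(2,4,6-trimethylphenyl)-1,3-dihydro-2H-imidazol-2-ylidene]prop-1-en-1-yl]oxy}pentanal | O=CCC[C@@H](C)O/C=C/C(O)=C1N(c2c(C)cc(C)cc2C)C=CN1c1c(C)cc(C)cc1C | intermediate (not isolated)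
8 | acyl azolium alkoxide: 2-{2-[(2S,3S,6R)-6-methyl-3-oxidooxan-2-yl]acetyl}-1,3-bis(2,4,6-trimethylphenyl)imidazol-3-ium | O=C(C[C@@H]1O[C@H](C)CC[C@@H]1[O-])c1n(-c2c(C)cc(C)cc2C)cc[n+]1-c1c(C)cc(C)cc1C | intermediate (not isolated)
9 | (3aS,5R,7aS)-5-methylhexahydro-2H-furo[3,2-b]pyran-2-one (cis-fused, all three ring hydrogens on one face) | O=C1C[C@@H]2O[C@H](C)CC[C@@H]2O1 | intermediate
10 | ethyl acetate | CC(=O)OCC | starting material
11 | ethyl 2-[(3aS,5R,7aS)-2-hydroxy-5-methylhexahydro-2H-furo[3,2-b]pyran-2-yl]acetate (both hemiketal epimers) | CCOC(=O)CC1(O)C[C@@H]2O[C@H](C)CC[C@@H]2O1 | intermediate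
12 | (5R)-5-methyldihydrofuran-2(3H)-one ((R)-γ-valerolactone) | C[C@@H]1CCC(=O)O1 | starting material
13 | (4R)-4-hydroxy-N-methoxy-N-methylpentanamide | C[C@@H](O)CCC(=O)N(C)OC | intermediate
14 | (4R)-4-[(tert-butyldimethylsilyl)oxy]-N-methoxy-N-methylpentanamide | C[C@@H](O[Si](C)(C)C(C)(C)C)CCC(=O)N(C)OC | intermediate
15 | (6R)-6-[(tert-butyldimethylsilyl)oxy]hept-1-en-3-one | C=CC(=O)CC[C@@H](C)O[Si](C)(C)C(C)(C)C | intermediate
16 | tert-butyl (3S)-3-hydroxypent-4-enoate | C=C[C@@H](O)CC(=O)OC(C)(C)C | starting material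
17 | tert-butyl (3S,4E,9R)-9-[(tert-butyldimethylsilyl)oxy]-3-hydroxy-6-oxodec-4-enoate | CC(C)(C)OC(=O)C[C@H](O)/C=C/C(=O)CC[C@@H](C)O[Si](C)(C)C(C)(C)C | intermediate
18 | Michael adduct: 6-tert-butyl 1-ethyl (3R,4S)-3-{(5R)-5-[(tert-butyldimethylsilyl)oxy]-2-oxohexyl}-4-hydroxy-2-[(3aS,5R,7aS)-2-hydroxy-5-methylhexahydro-2H-furo[3,2-b]pyran-2-yl]hexanedioate (epimers at C-2 and the hemiketal carbon) | CCOC(=O)C(C1(O)C[C@@H]2O[C@H](C)CC[C@@H]2O1)[C@H]([C@@H](O)CC(=O)OC(C)(C)C)CC(=O)CC[C@@H](C)O[Si](C)(C)C(C)(C)C | intermediate (not isolated)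
19 | tert-butyl 2-[(2S,3R)-3-{(5R)-5-[(tert-butyldimethylsilyl)oxy]-2-oxohexyl}-4-[(3aS,5R,7aS)-2-hydroxy-5-methylhexahydro-2H-furo[3,2-b]pyran-2-yl]-5-oxooxolan-2-yl]acetate (trans at C-2/C-3 of the oxolane; epimers at C-4 and the hemiketal carbon) | CC(C)(C)OC(=O)C[C@@H]1OC(=O)C(C2(O)C[C@@H]3O[C@H](C)CC[C@@H]3O2)[C@H]1CC(=O)CC[C@@H](C)O[Si](C)(C)C(C)(C)C | intermediate
20 | 2-[(2S,3R,4E)-3-[(5R)-5-hydroxy-2-oxohexyl]-4-[(3aS,5R,7aS)-5-methylhexahydro-2H-furo[3,2-b]pyran-2-ylidene]-5-oxooxolan-2-yl]acetic acid | C[C@@H](O)CCC(=O)C[C@@H]1/C(=C2/C[C@@H]3O[C@H](C)CC[C@@H]3O2)C(=O)O[C@H]1CC(=O)O | intermediate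
21 | mixed anhydride of 20 with 2-methyl-6-nitrobenzoic acid | C[C@@H](O)CCC(=O)C[C@@H]1/C(=C2/C[C@@H]3O[C@H](C)CC[C@@H]3O2)C(=O)O[C@H]1CC(=O)OC(=O)c1c(C)cccc1[N+](=O)[O-] | intermediate (not isolated)
22 | cordycicadin D (trans-fused γ-butyrolactone/ten-membered keto lactone carrying the (E)-(3aS,5R,7aS)-5-methylhexahydrofuro[3,2-b]pyran-2-ylidene group on the lactone α-carbon) | C[C@@H]1CCC(=O)C[C@@H]2/C(=C3/C[C@@H]4O[C@H](C)CC[C@@H]4O3)C(=O)O[C@H]2CC(=O)O1 | target

**Totals**

Total step count: 13. Longest linear sequence: 9 steps (steps 1–6 and 11–13).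

**Steps most likely to fail**

Step 5 (proposed new method). The carbene may engage the saturated aldehyde first, leading to Stetter or benzoin chemistry. The alkoxy homoenolate may be protonated or lose alkoxide before C–C bond formation. The cis/trans ratio at the ring fusion may be poor if lactonisation does not gate the outcome. The fallback uses known chemistry, sets out from 3 and returns at 9. Lemieux–Johnson cleavage of the terminal alkene of 3 (K2OsO4·2H2O, NaIO4, 2,6-lutidine) would give ethyl (2E)-3-{[(2R)-5-oxopentan-2-yl]oxy}prop-2-enoate F1. Samarium diiodide (SmI2) with methanol in THF would then effect the ketyl–olefin cyclisation of this β-alkoxyacrylate aldehyde to the 2,6-cis-2,3-trans tetrahydropyran ethyl 2-[(2S,3R,6R)-3-hydroxy-6-methyloxan-2-yl]acetate F2. Saponification with LiOH would give 2-[(2S,3R,6R)-3-hydroxy-6-methyloxan-2-yl]acetic acid F3. Mitsunobu lactonisation (PPh3, DIAD, toluene) would close the γ-lactone with inversion at the carbinol carbon and so deliver the cis-fused lactone 9.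

Step 11. Lactonisation may lag behind the Michael addition, so that the adduct is diverted into hemiketal, dihydrofuran or spiroketal manifolds in the next acid step. The γ-hydroxy enone may undergo base-induced redox isomerisation. Trans selectivity is lost if the equilibration is slow. The fallback forms the ester bond first and the C–C bond second; it sets out from 9 and 17 and returns at 19. Addition of the lithium enolate of benzyl acetate to 9 would give benzyl 2-[(3aS,5R,7aS)-2-hydroxy-5-methylhexahydro-2H-furo[3,2-b]pyran-2-yl]acetate F4. Hydrogenolysis over palladium on carbon (Pd/C, H2) would give 2-[(3aS,5R,7aS)-2-hydroxy-5-methylhexahydro-2H-furo[3,2-b]pyran-2-yl]acetic acid F5, to be used at once. Carbodiimide esterification (EDC·HCl, DMAP) with the hydroxyl group of 17 would give tert-butyl (3S,4E,9R)-9-[(tert-butyldimethylsilyl)oxy]-3-({2-[(3aS,5R,7aS)-2-hydroxy-5-methylhexahydro-2H-furo[3,2-b]pyran-2-yl]acetyl}oxy)-6-oxodec-4-enoate F6. A 5-exo-trig intramolecular Michael addition (Cs2CO3, MeCN) would then give 19.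

Step 13. The activated acid may undergo base-induced β-elimination of the lactone carboxylate, and oligomerisation may compete with the medium-ring closure.

**Further compounds**

F1 | step 5 | ethyl (2E)-3-{[(2R)-5-oxopentan-2-yl]oxy}prop-2-enoate | O=CCC[C@@H](C)O/C=C/C(=O)OCC
F2 | step 5 | ethyl 2-[(2S,3R,6R)-3-hydroxy-6-methyloxan-2-yl]acetate | CCOC(=O)C[C@@H]1O[C@H](C)CC[C@H]1O
F3 | step 5 | 2-[(2S,3R,6R)-3-hydroxy-6-methyloxan-2-yl]acetic acid | OC(=O)C[C@@H]1O[C@H](C)CC[C@H]1O
F4 | step 11 | benzyl 2-[(3aS,5R,7aS)-2-hydroxy-5-methylhexahydro-2H-furo[3,2-b]pyran-2-yl]acetate | O=C(CC1(O)C[C@@H]2O[C@H](C)CC[C@@H]2O1)OCc1ccccc1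
F5 | step 11 | 2-[(3aS,5R,7aS)-2-hydroxy-5-methylhexahydro-2H-furo[3,2-b]pyran-2-yl]acetic acid | OC(=O)CC1(O)C[C@@H]2O[C@H](C)CC[C@@H]2O1
F6 | step 11 | tert-butyl (3S,4E,9R)-9-[(tert-butyldimethylsilyl)oxy]-3-({2-[(3aS,5R,7aS)-2-hydroxy-5-methylhexahydro-2H-furo[3,2-b]pyran-2-yl]acetyl}oxy)-6-oxodec-4-enoate | CC(C)(C)OC(=O)C[C@H](OC(=O)CC1(O)C[C@@H]2O[C@H](C)CC[C@@H]2O1)/C=C/C(=O)CC[C@@H](C)O[Si](C)(C)C(C)(C)C
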